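Keep the books on the first end groups, the limiting reagent by charge (0.050 M against 0.0550 M), and watch how long they wait without a partner.

| flask | first end groups | second end groups | remark | time |
|---|---|---|---|---|
| blue | 0.050 M | 0.055 M | run made earlier |  |
| violet | 0.050 M | 0.083 M | run made earlier |  |
| eta | 0.050 M (in portions, 2, over 12 min) | 0.0550 M | first portion at the start, last at 12 min | 30 min |
| theta | 0.050 M | 0.0550 M (fed, over 12 min) | all else is in the flask from the start; the feed brings no volume worth counting | 30 min |
| beta | 0.050 M | 0.0550 M | everything together at the start | 30 min |
| epsilon | 0.050 M (fed, over 12 min) | 0.0550 M | all else is in the flask from the start; the feed brings no volume worth counting | 30 min |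

| run | time / min | links / % | first end groups / % |
|---|---|---|---|
| blue | 1.50 | 86.8 | 6.6 |
| blue | 5.00 | 91.3 | 0 |
| blue | 8.00 | 92.3 | 0.3 |
| blue | 12.0 | 92.1 | 0 |
| blue | 20.0 | 91.7 | 0.4 |
| blue | 25.0 | 93.2 | 0.6 |
| blue | 30.0 | 94.0 | 0 |
| violet | 0.667 | 92.5 | 6.8 |
| violet | 1.00 | 96.0 | 1.6 |
| violet | 1.50 | 96.7 | 0 |
| violet | 2.50 | 96.6 | 0 |
| violet | 4.00 | 95.0 | 0 |
| violet | 6.00 | 97.1 | 0 |
| violet | 10.0 | 97.9 | 0 |

(readings scatter by 1 percentage point)

- which flask leads in amount of links, in percent of the first end groups charged ("all alike" within 1.5 percentage points) (eta / theta / beta / epsilon / all alike)
- how much links is there at the end, in percent of the first end groups charged: eta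
- how much links is there at the end, in percent of the first end groups charged: theta
- how much links is there at the end, in percent of the first end groups charged: beta
- how much links is there at the end, in percent of the first end groups charged: epsilon



The first entry in the ledger is links. Their late readings leave a loss entry of 7.57% of the charge in the blue run and 3.34% in the violet run. I read this loss as two first end groups meeting, so it should follow the ratio of first to second end groups along the way. Summed over the charge, that ratio is 0.760 for blue and 0.391 for violet. Dividing gives 0.0996 and 0.0854, which I average to a selectivity factor, as read from these scattered readings, of 0.0924. The first readings of both runs give a link constant of about 97.5 L mol⁻¹ min⁻¹.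

For beta I then reckon the books to close at 93.0% links. In theta the first end groups wait in the flask, and at the start a fed second end group is met within about 0.205 min, far shorter than the feed of 12 min. So I let links grow at the feed rate and the loss with the square of what waits. The waiting number W is the starting loss rate divided by the feed rate, here 4.92. As a rough form of my own, I close the ledger at a link fraction of 1/√(1 + 2W/3), which for theta is 48.4%. I set no figure of my own for eta and epsilon.

The forecast names beta as leader at 93.5%, gives eta 93% and epsilon 92.8%, and for theta, where it says “the side step is far worse”, gives 72%, above my figure.

The flasks give links of 72.7% in eta, 49.9% in theta, 93.0% in beta and 72.6% in epsilon, so beta leads.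

    first end groups + links → side product (k = 0.0170 L mol⁻¹ s⁻¹)
    2 first end groups → homo dimer (k = 0.0552 L mol⁻¹ s⁻¹)
    first end groups + second end groups → links + by-product (k = 1.74 L mol⁻¹ s⁻¹)
    second end groups → decomposed reagent (k = 8.98 × 10⁻⁴ s⁻¹)

Theta's ledger stands at 30.0 min with links 49.9%, homo dimer 46.1% and side product 4.07%, each counted by the first end groups it holds, against my 48.4% for links. The neighbouring flask is theta with the first end groups cut to 0.020 M, which makes 2.75 equiv of second end groups. W falls with the square of that charge to 0.786, so the same form gives 81.0%. That neighbouring flask gives links of 77.2%, and its ledger ends at 30.0 min with homo dimer 20.3% and side product 2.53%.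

(Readings and results stem from a simulated flask with made-up constants; the scatter is artificial.)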